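**Retrosynthetic overview**
1. The aryl ester C–O bond between O4 of ring A and the carboxyl carbon of ring B is cut into benzyl 2,4-dihydroxy-6-pentylbenzoate and 3-chloro-2-hydroxy-4-methoxy-6-propylbenzoic acid; the ring-A acid is uncovered last by benzyl ester hydrogenolysis.
2. The route rests on ring A (C1 carboxyl, C2 OH, C4 O-acyl, C6 pentyl): its oxygens sit on alternate carbons as in a folded 3,5,7-trioxododecanoyl chain, so the ring is opened at its C1–C6 bond (aldol) to benzyl 3,5,7-trioxododecanoate, released from a diketo-dioxinone and benzyl alcohol through an acylketene.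
3. The diketo-dioxinone comes from 2,2,6-trimethyl-4H-1,3-dioxin-4-one by two Claisen-type chain extensions (acetyl chloride, then the Weinreb amide of hexanoic acid).
4. Ring B is carried from 3,5-dimethoxybenzaldehyde: propyl by Wittig olefination and hydrogenation, Cl at C3 by lithiation between the two methoxy groups, C1 by Rieche formylation, chelation-controlled demethylation at O2, Pinnick oxidation.
5. Ring order: ring A is the only ring formed (step 4); ring B is an intact benzene ring throughout.

Key step: step 4

Remark: the target has no stereocentre; the alkene geometry of the Wittig product and the configuration of the transient aldol adduct and α-chloro ether are of no consequence, because these elements are destroyed in the same or the next step.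

**Step 1**
Reactants: 1 hexanoyl chloride
Product: 2 N-methoxy-N-methylhexanamide
Conditions: MeNH(OMe)·HCl, Et3N (2.2 equiv), CH2Cl2, 0 °C → rt
Reagents that add atoms: N,O-dimethylhydroxylamine hydrochloride, CNOC.Cl
Why: Schotten–Baumann-type N-acylation of the hydroxylamine freed by Et3N should give the Weinreb amide cleanly, since the amide is not acylated further.

**Step 2**
Reactants: 3 2,2,6-trimethyl-4H-1,3-dioxin-4-one; 4 acetyl chloride
Product: 6 2,2-dimethyl-6-(2-oxopropyl)-4H-1,3-dioxin-4-one, via lithium dienolate 5 (not isolated)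
Conditions: 3 (2.0 equiv), LiN(SiMe3)2 (2.0 equiv), THF, −78 °C; then 4 (1.0 equiv), −78 °C; 1 M aq. HCl quench
Reagents that add atoms: none
Why: Deprotonation of the C6 methyl group gives the cross-conjugated dienolate 5, which should undergo vinylogous Claisen-type C-acylation at its terminal carbon, the second equivalent of 5 taking the proton of the more acidic product so that it is held as its enolate and not acylated twice.

**Step 3**
Reactants: 6 2,2-dimethyl-6-(2-oxopropyl)-4H-1,3-dioxin-4-one; 2 N-methoxy-N-methylhexanamide
Product: 8 2,2-dimethyl-6-(2,4-dioxononyl)-4H-1,3-dioxin-4-one, via dilithium dianion 7 (not isolated)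
Conditions: LiN(iPr)2 (2.2 equiv), THF, −78 °C; then 2, −78 → −20 °C; 1 M aq. HCl quench
Reagents that add atoms: none
Why: The terminal carbanion of dianion 7 is its most nucleophilic site and should add to the Weinreb amide (Weinreb ketone synthesis used as a Claisen-type acylation of a β-dicarbonyl dianion), the chelated adduct releasing the 1,3-diketone only on quench so that no over-acylation occurs.

**Step 4**
Reactants: 8 2,2-dimethyl-6-(2,4-dioxononyl)-4H-1,3-dioxin-4-one; 9 benzyl alcohol
Product: 13 benzyl 2,4-dihydroxy-6-pentylbenzoate, via acylketene 10 (not isolated), via benzyl 3,5,7-trioxododecanoate 11 (not isolated), via cyclic aldol adduct 12 (not isolated)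
Conditions: 9 (3 equiv), PhMe, 110 °C; cool, then Cs2CO3 (1.5 equiv), iPrOH/CH2Cl2, rt; then 1 M aq. HCl, rt
Reagents that add atoms: none
Why: Heating 8 should cause a retro-[4+2] (retro-hetero-Diels–Alder) loss of acetone to acylketene 10, which benzyl alcohol, present in excess from the start, captures at the ketene carbon to give triketo ester 11. Cs2CO3 then equilibrates the enolates of 11, and chain carbon C2 (between the ester and the C3 ketone) adds to the C7 ketone, forming the C1–C6 bond of ring A in a 6-exo-trig aldol closure to 12 (enolendo when counted through the C3 enolate, enolexo through the ester enolate, both allowed for a six-membered ring). E1cB loss of one molecule of water from 12 and enolisation of the two remaining ring ketones, completed on acidification, should deliver the aromatic resorcylate 13; the closest known reaction type is the thermolysis, alcohol trapping and aldol aromatisation of diketo-dioxinones to resorcylate esters, a laboratory form of polyketide aldol cyclisation. No stereocentre remains in 13, so the two stereocentres of 12 need no control. The step needs C2-to-C7 aldol closure in preference to C6-to-C1 Claisen closure (an acylphloroglucinol), to aldol closure from C8 onto C3 and to O-acylation giving a 4-hydroxy-2-pyranone: the C4 and C6 methylenes, although more acidic than C2, reach a ketone only through four-membered rings and C6 reaches only the poorly electrophilic ester, C8 is singly activated, and C2 is the one doubly activated carbon placed six atoms from a ketone. Pyranone formation is held back by the excess of benzyl alcohol during thermolysis and by running the base stage at room temperature.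

**Step 5**
Reactants: 14 3,5-dimethoxybenzaldehyde
Product: 15 1,3-dimethoxy-5-(prop-1-en-1-yl)benzene (E/Z mixture)
Conditions: EtPPh3Br, KOtBu, THF, 0 °C; then 14, 0 °C → rt
Reagents that add atoms: ethyltriphenylphosphonium bromide, CC[P+](c1ccccc1)(c1ccccc1)c1ccccc1.[Br-]
Why: Wittig olefination of an aromatic aldehyde with a non-stabilised ylide is reliable, and the alkene geometry is irrelevant because the double bond is saturated next.

**Step 6**
Reactants: 15 1,3-dimethoxy-5-(prop-1-en-1-yl)benzene
Product: 16 1,3-dimethoxy-5-propylbenzene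
Conditions: H2 (1 atm), 10% Pd/C, EtOAc, rt
Reagents that add atoms: none
Why: Heterogeneous catalytic hydrogenation of a styrenic alkene should be fast and leaves the aryl methyl ethers untouched.

**Step 7**
Reactants: 16 1,3-dimethoxy-5-propylbenzene
Product: 18 2-chloro-1,3-dimethoxy-5-propylbenzene, via aryllithium 17 (not isolated)
Conditions: n-BuLi (1.2 equiv), THF, 0 °C → rt; then C2Cl6 (1.3 equiv), −78 °C → rt
Reagents that add atoms: hexachloroethane, ClC(Cl)(Cl)C(Cl)(Cl)Cl
Why: Directed ortho-metalation takes place at the ring carbon flanked by both methoxy groups, and chlorination of aryllithium 17 with C2Cl6 places the chlorine between the two oxygens (the future C3 of ring B) without relying on the site selectivity of an electrophilic chlorination.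

**Step 8**
Reactants: 18 2-chloro-1,3-dimethoxy-5-propylbenzene
Product: 20 3-chloro-2,4-dimethoxy-6-propylbenzaldehyde, via chloro(methoxy)methyl arene 19 (not isolated)
Conditions: Cl2CHOMe (1.5 equiv), TiCl4 (2.2 equiv), CH2Cl2, −10 → 0 °C; then ice-cold 1 M aq. HCl
Reagents that add atoms: dichloromethyl methyl ether, COC(Cl)Cl; water, O
Why: Rieche formylation (Friedel–Crafts attack of the TiCl4-activated dichloromethyl ether, then hydrolysis of 19 on work-up) should occur at one of the two free positions, which are equivalent by symmetry and each ortho to one methoxy group and para to the other.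

**Step 9**
Reactants: 20 3-chloro-2,4-dimethoxy-6-propylbenzaldehyde
Product: 21 3-chloro-2-hydroxy-4-methoxy-6-propylbenzaldehyde
Conditions: BCl3 (1.5 equiv, 1 M in CH2Cl2), CH2Cl2, −78 → 0 °C; then H2O
Reagents that add atoms: none
Why: Chelation-controlled Lewis acid ether cleavage: BCl3 bound to the formyl oxygen and the ortho methoxy group in a six-membered chelate lets chloride remove only that methyl group, the unchelated 4-methoxy group being expected to survive at or below 0 °C.

**Step 10**
Reactants: 21 3-chloro-2-hydroxy-4-methoxy-6-propylbenzaldehyde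
Product: 22 3-chloro-2-hydroxy-4-methoxy-6-propylbenzoic acid
Conditions: NaClO2 (3 equiv), NaH2PO4 (3 equiv), 2-methylbut-2-ene (20 equiv), t-BuOH/THF/H2O, 0 °C → rt
Reagents that add atoms: sodium chlorite, [Na+].[O-]Cl=O
Why: Pinnick oxidation converts the aldehyde to the acid under mildly acidic conditions, and the large excess of alkene consumes the hypochlorous acid by-product before it can chlorinate the free C5 position of the electron-rich ring.

**Step 11**
Reactants: 13 benzyl 2,4-dihydroxy-6-pentylbenzoate; 22 3-chloro-2-hydroxy-4-methoxy-6-propylbenzoic acid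
Product: 24 benzyl 4-[(3-chloro-2-hydroxy-4-methoxy-6-propylbenzoyl)oxy]-2-hydroxy-6-pentylbenzoate, via mixed trifluoroacetic anhydride 23 (not isolated)
Conditions: (CF3CO)2O (5 equiv), PhMe, rt; then H2O/MeOH work-up
Reagents that add atoms: none
Why: Mixed-anhydride esterification (the classical depside coupling): the hindered, electron-rich acid is activated as 23 and should acylate the unchelated 4-OH of 13, while the 2-OH groups of both partners are hydrogen-bonded to their ortho carbonyl groups and should not compete.

**Step 12**
Reactants: 24 benzyl 4-[(3-chloro-2-hydroxy-4-methoxy-6-propylbenzoyl)oxy]-2-hydroxy-6-pentylbenzoate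
Product: 25 4-[(3-chloro-2-hydroxy-4-methoxy-6-propylbenzoyl)oxy]-2-hydroxy-6-pentylbenzoic acid
Conditions: H2 (1 atm), 10% Pd/C, EtOAc, rt, stopped as soon as 24 is consumed
Reagents that add atoms: none
Why: Hydrogenolysis of a benzyl ester over Pd/C in neutral ethyl acetate should be much faster than reduction of the C–Cl bond of an electron-rich aryl chloride when no base is present, and the aryl ester linkage of the depside is inert to these conditions.

**Compound list**
1 | hexanoyl chloride | CCCCCC(Cl)=O | starting material
2 | N-methoxy-N-methylhexanamide | CCCCCC(=O)N(C)OC | intermediate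
3 | 2,2,6-trimethyl-4H-1,3-dioxin-4-one | CC1=CC(=O)OC(C)(C)O1 | starting material
4 | acetyl chloride | CC(Cl)=O | starting material
5 | lithium 2,2-dimethyl-6-methylidene-1,3-dioxin-4-olate (lithium dienolate of 3) | C=C1C=C(O[Li])OC(C)(C)O1 | intermediate
6 | 2,2-dimethyl-6-(2-oxopropyl)-4H-1,3-dioxin-4-one | CC(=O)CC1=CC(=O)OC(C)(C)O1 | intermediate
7 | dilithium dianion of 6 (enolate oxygen and terminal carbon lithiated) | [Li]CC(O[Li])=CC1=CC(=O)OC(C)(C)O1 | intermediate
8 | 2,2-dimethyl-6-(2,4-dioxononyl)-4H-1,3-dioxin-4-one | CCCCCC(=O)CC(=O)CC1=CC(=O)OC(C)(C)O1 | intermediate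
9 | benzyl alcohol | OCc1ccccc1 | starting material
10 | 3,5,7-trioxododec-1-en-1-one (acylketene) | CCCCCC(=O)CC(=O)CC(=O)C=C=O | intermediate
11 | benzyl 3,5,7-trioxododecanoate | CCCCCC(=O)CC(=O)CC(=O)CC(=O)OCc1ccccc1 | intermediate
12 | benzyl 2-hydroxy-4,6-dioxo-2-pentylcyclohexane-1-carboxylate (diastereomer mixture) | CCCCCC1(O)CC(=O)CC(=O)C1C(=O)OCc2ccccc2 | intermediate
13 | benzyl 2,4-dihydroxy-6-pentylbenzoate | CCCCCc1cc(O)cc(O)c1C(=O)OCc1ccccc1 | intermediate
14 | 3,5-dimethoxybenzaldehyde | COc1cc(C=O)cc(OC)c1 | starting material
15 | 1,3-dimethoxy-5-(prop-1-en-1-yl)benzene (E/Z mixture) | CC=Cc1cc(OC)cc(OC)c1 | intermediate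
16 | 1,3-dimethoxy-5-propylbenzene | CCCc1cc(OC)cc(OC)c1 | intermediate
17 | (2,6-dimethoxy-4-propylphenyl)lithium | [Li]c1c(OC)cc(CCC)cc1OC | intermediate
18 | 2-chloro-1,3-dimethoxy-5-propylbenzene | CCCc1cc(OC)c(Cl)c(OC)c1 | intermediate
19 | 3-chloro-1-[chloro(methoxy)methyl]-2,4-dimethoxy-6-propylbenzene (racemic) | CCCc1cc(OC)c(Cl)c(OC)c1C(Cl)OC | intermediate
20 | 3-chloro-2,4-dimethoxy-6-propylbenzaldehyde | CCCc1cc(OC)c(Cl)c(OC)c1C=O | intermediate
21 | 3-chloro-2-hydroxy-4-methoxy-6-propylbenzaldehyde | CCCc1cc(OC)c(Cl)c(O)c1C=O | intermediate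
22 | 3-chloro-2-hydroxy-4-methoxy-6-propylbenzoic acid | CCCc1cc(OC)c(Cl)c(O)c1C(=O)O | intermediate
23 | 3-chloro-2-hydroxy-4-methoxy-6-propylbenzoic trifluoroacetic anhydride | CCCc1cc(OC)c(Cl)c(O)c1C(=O)OC(=O)C(F)(F)F | intermediate
24 | benzyl 4-[(3-chloro-2-hydroxy-4-methoxy-6-propylbenzoyl)oxy]-2-hydroxy-6-pentylbenzoate | CCCCCc1cc(OC(=O)c2c(CCC)cc(OC)c(Cl)c2O)cc(O)c1C(=O)OCc1ccccc1 | intermediate
25 | 4-[(3-chloro-2-hydroxy-4-methoxy-6-propylbenzoyl)oxy]-2-hydroxy-6-pentylbenzoic acid | CCCCCc1cc(OC(=O)c2c(CCC)cc(OC)c(Cl)c2O)cc(O)c1C(=O)O | target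

**Total step count:** 12
**Longest linear sequence:** 8 steps (steps 5, 6, 7, 8, 9, 10, 11 and 12, from 14)

**Steps most likely to fail**

Step 4. The acylketene may be captured by the enol oxygen of its own C5 carbonyl faster than by benzyl alcohol, which would divert material to a pyranone, or the triketo ester may close in the Claisen sense during the base stage. The fallback sets out from 8 and avoids the ketene altogether. Et3N in CH2Cl2 at rt should aromatise 8 directly, the dioxinone C5 adding to the terminal ketone in the same aldol sense, to give 7-hydroxy-2,2-dimethyl-5-pentyl-4H-1,3-benzodioxin-4-one F1. KOH in DMSO/H2O, followed by cold acidification, should open the acetonide to 2,4-dihydroxy-6-pentylbenzoic acid F2. BnBr with KHCO3 in DMF then alkylates only the carboxylate and returns to the route at 13.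

Step 11. The mixed anhydride may acylate the free 2-OH of a second molecule of the acid (self-condensation), or trifluoroacetylation of the phenol may outrun aroylation. The fallback sets out from 21 and masks the interfering hydroxyl. BnBr with K2CO3 in DMF should give 2-(benzyloxy)-3-chloro-4-methoxy-6-propylbenzaldehyde F3, and Pinnick oxidation as in step 10 should give 2-(benzyloxy)-3-chloro-4-methoxy-6-propylbenzoic acid F4. Steglich esterification of F4 with 13 (DCC, catalytic DMAP, CH2Cl2) should give benzyl 4-{[2-(benzyloxy)-3-chloro-4-methoxy-6-propylbenzoyl]oxy}-2-hydroxy-6-pentylbenzoate F5. Hydrogenolysis over 10% Pd/C in EtOAc removes both benzyl groups and comes back to the route at 25.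

Step 12. Reductive loss of the aryl chlorine may compete with cleavage of the benzyl C–O bond. The fallback sets out from 8 and uses an ester that is removed without hydrogen. Thermolysis of 8 in toluene with allyl alcohol in place of 9 should give allyl 3,5,7-trioxododecanoate F6, which the same Cs2CO3 and acid treatment should convert to allyl 2,4-dihydroxy-6-pentylbenzoate F7. Coupling of F7 with 22 under the conditions of step 11 should give allyl 4-[(3-chloro-2-hydroxy-4-methoxy-6-propylbenzoyl)oxy]-2-hydroxy-6-pentylbenzoate F8. Catalytic Pd(PPh3)4 with N-methylaniline as allyl acceptor in THF at rt should then release the acid, coming back to the route at 25.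

**Further compounds**
F1 | step 4 | 7-hydroxy-2,2-dimethyl-5-pentyl-4H-1,3-benzodioxin-4-one | CCCCCc1cc(O)cc2OC(C)(C)OC(=O)c12
F2 | step 4 | 2,4-dihydroxy-6-pentylbenzoic acid | CCCCCc1cc(O)cc(O)c1C(=O)O
F3 | step 11 | 2-(benzyloxy)-3-chloro-4-methoxy-6-propylbenzaldehyde | CCCc1cc(OC)c(Cl)c(OCc2ccccc2)c1C=O
F4 | step 11 | 2-(benzyloxy)-3-chloro-4-methoxy-6-propylbenzoic acid | CCCc1cc(OC)c(Cl)c(OCc2ccccc2)c1C(=O)O
F5 | step 11 | benzyl 4-{[2-(benzyloxy)-3-chloro-4-methoxy-6-propylbenzoyl]oxy}-2-hydroxy-6-pentylbenzoate | CCCCCc1cc(OC(=O)c2c(CCC)cc(OC)c(Cl)c2OCc3ccccc3)cc(O)c1C(=O)OCc4ccccc4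
F6 | step 12 | allyl 3,5,7-trioxododecanoate | CCCCCC(=O)CC(=O)CC(=O)CC(=O)OCC=C
F7 | step 12 | allyl 2,4-dihydroxy-6-pentylbenzoate | CCCCCc1cc(O)cc(O)c1C(=O)OCC=C
F8 | step 12 | allyl 4-[(3-chloro-2-hydroxy-4-methoxy-6-propylbenzoyl)oxy]-2-hydroxy-6-pentylbenzoate | CCCCCc1cc(OC(=O)c2c(CCC)cc(OC)c(Cl)c2O)cc(O)c1C(=O)OCC=C
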